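The C6–C7 single bond between the oleate-bearing ring (C1–C6) and the polyene is the disconnection on which the route rests. A Suzuki–Miyaura coupling in the last step joins an all-E C31 decaenyl pinacol boronate to a C9 cyclohexenyl triflate that already holds the (3R) centre and the oleate, completing the undecaene in one operation. The step exploits that C6 sits between quaternary C1 (gem-dimethyl) and methyl-bearing C5: the parent ketone enolises only towards C5, so one regiodefined triflate forms. The boronate comes from β-apo-8'-carotenal (retinyl C20 ylide plus a C10 dialdehyde monoacetal), the triflate from ketoisophorone via enzymatic reduction to (4R,6R)-actinol.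

Key step: step 11

Remark on the chemistry (assumption): a retinyl C20 ylide needs the unsymmetrical C10 partner 2,6-dimethylocta-2,4,6-trienedial (the symmetrical 2,7-dimethyl isomer would put the C13' methyl on C14'), built here as its mono(dimethyl acetal) 5, masked at the formyl group next to the methyl-bearing carbon (future C8'); the two reductases of step 8 are taken as accessible recombinant enzymes.

Step 1
Reactants: 1 1,1-dimethoxypropan-2-one (pyruvaldehyde dimethyl acetal)
Product: 2 (E)-4,4-dimethoxy-3-methylbut-2-enenitrile
Conditions: diethyl cyanomethylphosphonate, NaH, THF, 0 °C to rt; chromatography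
Reagents that add atoms: diethyl cyanomethylphosphonate, CCOP(=O)(CC#N)OCC
Why: Horner–Wadsworth–Emmons olefination, in which the sodium phosphonate anion adds to the acetal-activated ketone and the oxaphosphetane collapses to the conjugated nitrile, the E isomer (cyano trans to the bulkier acetal carbon) being favoured and the minor Z isomer being removed by chromatography.

Step 2
Reactants: 2 (E)-4,4-dimethoxy-3-methylbut-2-enenitrile
Product: 3 (E)-4,4-dimethoxy-3-methylbut-2-enal
Conditions: i-Bu2AlH, hexane/Et2O, −78 °C; then wet SiO2, 0 °C
Reagents that add atoms: water, O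
Why: Partial reduction of a nitrile, in which one hydride adds to give an N-aluminio aldimine that is stable at low temperature and is hydrolysed on wet silica to the enal under conditions too mild to open the dimethyl acetal.

Step 3
Reactants: 3 (E)-4,4-dimethoxy-3-methylbut-2-enal
Product: 4 (2E,4E,6E)-8,8-dimethoxy-3,7-dimethylocta-2,4,6-trienenitrile
Conditions: diethyl (3-cyano-2-methylallyl)phosphonate, NaH, THF, 0 °C to rt; chromatography
Reagents that add atoms: diethyl (3-cyano-2-methylallyl)phosphonate (E drawn, sold as an E/Z mixture), CCOP(=O)(C/C(C)=C/C#N)OCC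
Why: Horner–Wadsworth–Emmons olefination with the C5 allylic phosphonate, whose anion reacts at the phosphorus-bearing carbon to form the new disubstituted C4=C5 bond with E geometry and complete the 2,6-dimethyloctatriene skeleton, any 2Z isomer being separated by chromatography.

Step 4
Reactants: 4 (2E,4E,6E)-8,8-dimethoxy-3,7-dimethylocta-2,4,6-trienenitrile
Product: 5 (2E,4E,6E)-8,8-dimethoxy-3,7-dimethylocta-2,4,6-trienal, the mono(dimethyl acetal) of (2E,4E,6E)-2,6-dimethylocta-2,4,6-trienedial
Conditions: i-Bu2AlH, hexane/Et2O, −78 °C; then wet SiO2, 0 °C
Reagents that add atoms: water, O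
Why: Partial reduction of the conjugated nitrile through the N-aluminio aldimine, as in step 2, should free only the formyl group at the CH= terminus while the acetal at the other terminus stays in place.

Step 5
Reactants: 6 all-trans-retinyl acetate
Product: 7 all-trans-retinyltriphenylphosphonium bromide
Conditions: PPh3·HBr, MeOH, 20 °C, dark
Reagents that add atoms: triphenylphosphine hydrobromide, [Br-].[PH+](c1ccccc1)(c1ccccc1)c1ccccc1
Why: Allylic substitution, in which the acid ionises the allylic acetate and triphenylphosphine traps the delocalised retinyl cation at its terminal carbon, the all-E salt being expected to crystallise.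

Step 6
Reactants: 7 all-trans-retinyltriphenylphosphonium bromide; 5 (2E,4E,6E)-8,8-dimethoxy-3,7-dimethylocta-2,4,6-trienal
Product: 10 all-E β-apo-8'-carotenal (C30 aldehyde), via retinylidene ylide 8 (not isolated), via C30 dimethyl acetal 9 (not isolated)
Conditions: NaOMe, MeOH/CH2Cl2, 0 °C to rt; then aq. H2SO4 (cat.), acetone, rt; then heptane, reflux, argon, dark; crystallisation
Reagents that add atoms: water, O
Why: Wittig olefination in which the semistabilised ylide can attack only the single free formyl group of 5 (the other terminus is an acetal), so the methyl groups land on C13' and C9'; dilute acid then unmasks the α-methyl enal and heating equilibrates the new disubstituted C15=C15' alkene to E while the all-E aldehyde crystallises.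

Step 7
Reactants: 10 all-E β-apo-8'-carotenal; 11 2-(dichloromethyl)-4,4,5,5-tetramethyl-1,3,2-dioxaborolane
Product: 13 all-E C31 decaenyl pinacol boronate, via diiodomethyl pinacol boronate 12 (not isolated)
Conditions: CrCl2, LiI, THF, 25 °C, argon, dark
Reagents that add atoms: none
Why: Takai-type boryl olefination, in which iodide exchange gives the diiodide, divalent chromium reduces it to a geminal dichromium species that adds to the aldehyde, and elimination of the chromium oxide delivers the E-alkenyl boronate, adding carbon C7.

Step 8
Reactants: 14 ketoisophorone (2,6,6-trimethylcyclohex-2-ene-1,4-dione)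
Product: 16 (4R,6R)-4-hydroxy-2,2,6-trimethylcyclohexanone (actinol), via (6R)-levodione 15 (not isolated)
Conditions: ene-reductase OYE2, NADP+ (cat.), glucose dehydrogenase, D-glucose, phosphate buffer pH 7, 30 °C; then levodione reductase, NAD+ (cat.), 30 °C; recrystallisation
Reagents that add atoms: none
Why: Enzymatic asymmetric reduction, in which the flavin-dependent ene-reductase adds hydride and a proton across the ring C=C to set the methyl-bearing centre as R and the levodione reductase then delivers hydride to one face of the unhindered C4 carbonyl only (the C1 carbonyl is shielded by the flanking gem-dimethyl and methyl groups), setting the 4R carbinol centre that becomes C3 of the target, while recrystallisation removes any cis diastereomer, which would otherwise end as the (3S) enantiomer once the methyl centre is erased.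

Step 9
Reactants: 16 (4R,6R)-actinol; 17 oleoyl chloride ((Z)-octadec-9-enoyl chloride)
Product: 18 (1R,5R)-3,3,5-trimethyl-4-oxocyclohexyl (Z)-octadec-9-enoate (actinol oleate)
Conditions: pyridine, DMAP (cat.), CH2Cl2, 0 °C to rt
Reagents that add atoms: none
Why: DMAP-catalysed O-acylation (nucleophilic acyl substitution via the acylpyridinium ion) of the secondary alcohol, which leaves the carbinol configuration untouched because its C–O bond is not broken, and the γ-placed acyloxy group cannot be lost by β-elimination.

Step 10
Reactants: 18 actinol oleate
Product: 19 (1R)-3,5,5-trimethyl-4-(trifluoromethylsulfonyloxy)cyclohex-3-en-1-yl (Z)-octadec-9-enoate (ring enol triflate)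
Conditions: Tf2O, 2,6-di-tert-butyl-4-methylpyridine, CH2Cl2, 0 °C to rt
Reagents that add atoms: triflic anhydride, O=S(=O)(OS(=O)(=O)C(F)(F)F)C(F)(F)F
Why: Enol triflation, in which triflic anhydride activates the ketone oxygen and the hindered, non-nucleophilic pyridine removes the only α-hydrogen, which sits on the methyl-bearing carbon because the other α-carbon is quaternary, so a single regioisomer forms, the methyl stereocentre is erased, the oxygen-bearing centre is untouched and no strong base is present to enolise the ester.

Step 11
Reactants: 13 all-E C31 decaenyl pinacol boronate; 19 ring enol triflate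
Product: 20 (3R)-β-cryptoxanthin oleate (target)
Conditions: Pd2(dba)3 (cat.), SPhos (2-dicyclohexylphosphino-2',6'-dimethoxybiphenyl), aq. K3PO4, THF, 45 °C, argon, dark
Reagents that add atoms: none
Why: Zerovalent palladium carrying the bulky biaryl phosphine inserts into the C6–OTf bond of the hindered ring alkene, the phosphate-activated E-alkenyl boronate transfers C7 with retention, and reductive elimination forms the C6–C7 single bond; the closest known reaction type is the Suzuki–Miyaura coupling of 2,6,6-trimethylcyclohexenyl triflates with polyenyl boron reagents used for ring-to-chain unions of retinoids. No ring is closed and no stereocentre is created; the existing C3 centre is three bonds from the reacting carbon and cannot epimerise. The step needs retention of E geometry at C7=C8 and at the other chain alkenes, which stereospecific transmetalation and reductive elimination under mild, dark, oxygen-free conditions should secure. It also needs chemoselectivity for the alkenyl triflate, secured because the substrate has a single C–OTf site while the homoallylic oleate ester and its isolated Z alkene are inert to zerovalent palladium and aqueous phosphate at 45 °C. Regiochemistry is fixed beforehand, because C6 lies between quaternary C1 and methyl-bearing C5.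

Compound list
1 | 1,1-dimethoxypropan-2-one | CC(=O)C(OC)OC | starting material
2 | (E)-4,4-dimethoxy-3-methylbut-2-enenitrile | N#C/C=C(C)/C(OC)OC | intermediate
3 | (E)-4,4-dimethoxy-3-methylbut-2-enal | O=C/C=C(C)/C(OC)OC | intermediate
4 | (2E,4E,6E)-8,8-dimethoxy-3,7-dimethylocta-2,4,6-trienenitrile | N#C/C=C(C)/C=C/C=C(C)/C(OC)OC | intermediate
5 | (2E,4E,6E)-8,8-dimethoxy-3,7-dimethylocta-2,4,6-trienal (monoacetal of 2,6-dimethylocta-2,4,6-trienedial) | O=C/C=C(C)/C=C/C=C(C)/C(OC)OC | intermediate
6 | all-trans-retinyl acetate | CC(=O)OC/C=C(C)/C=C/C=C(C)/C=C/C1=C(C)CCCC1(C)C | starting material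
7 | all-trans-retinyltriphenylphosphonium bromide | C(/C=C(C)/C=C/C=C(C)/C=C/C1=C(C)CCCC1(C)C)[P+](c2ccccc2)(c3ccccc3)c4ccccc4.[Br-] | intermediate
8 | retinylidene triphenylphosphorane (ylide, not isolated) | [CH-](/C=C(C)/C=C/C=C(C)/C=C/C1=C(C)CCCC1(C)C)[P+](c2ccccc2)(c3ccccc3)c4ccccc4 | intermediate
9 | β-apo-8'-carotenal dimethyl acetal (drawn 15E; 15Z also present before equilibration; not isolated) | COC(OC)/C(C)=C/C=C/C(C)=C/C=C/C=C(C)/C=C/C=C(C)/C=C/C1=C(C)CCCC1(C)C | intermediate
10 | all-E β-apo-8'-carotenal | O=C/C(C)=C/C=C/C(C)=C/C=C/C=C(C)/C=C/C=C(C)/C=C/C1=C(C)CCCC1(C)C | intermediate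
11 | 2-(dichloromethyl)-4,4,5,5-tetramethyl-1,3,2-dioxaborolane | ClC(Cl)B1OC(C)(C)C(C)(C)O1 | starting material
12 | 2-(diiodomethyl)-4,4,5,5-tetramethyl-1,3,2-dioxaborolane (not isolated) | IC(I)B1OC(C)(C)C(C)(C)O1 | intermediate
13 | all-E C31 decaenyl pinacol boronate | CC1(C)OB(/C=C/C(C)=C/C=C/C(C)=C/C=C/C=C(C)/C=C/C=C(C)/C=C/C2=C(C)CCCC2(C)C)OC1(C)C | intermediate
14 | ketoisophorone | CC1=CC(=O)CC(C)(C)C1=O | starting material
15 | (6R)-2,2,6-trimethylcyclohexane-1,4-dione (levodione, not isolated) | O=C1C[C@@H](C)C(=O)C(C)(C)C1 | intermediate
16 | (4R,6R)-4-hydroxy-2,2,6-trimethylcyclohexanone (actinol) | O[C@@H]1C[C@@H](C)C(=O)C(C)(C)C1 | intermediate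
17 | oleoyl chloride | CCCCCCCC/C=C\CCCCCCCC(=O)Cl | starting material
18 | (1R,5R)-3,3,5-trimethyl-4-oxocyclohexyl (Z)-octadec-9-enoate | CCCCCCCC/C=C\CCCCCCCC(=O)O[C@@H]1C[C@@H](C)C(=O)C(C)(C)C1 | intermediate
19 | (1R)-3,5,5-trimethyl-4-(trifluoromethylsulfonyloxy)cyclohex-3-en-1-yl (Z)-octadec-9-enoate | CCCCCCCC/C=C\CCCCCCCC(=O)O[C@@H]1CC(C)=C(OS(=O)(=O)C(F)(F)F)C(C)(C)C1 | intermediate
20 | (3R)-β-cryptoxanthin oleate | CCCCCCCC/C=C\CCCCCCCC(=O)O[C@@H]1CC(C)=C(/C=C/C(C)=C/C=C/C(C)=C/C=C/C=C(C)/C=C/C=C(C)/C=C/C2=C(C)CCCC2(C)C)C(C)(C)C1 | target

Total step count: 11. Longest linear sequence: 7 steps (steps 1, 2, 3, 4, 6, 7 and 11).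

Steps most likely to fail

Step 11. Oxidative addition and transmetalation at the hindered triflate may be slow, so that base-promoted protodeboronation and geometric isomerisation of the light- and air-sensitive decaenyl boronate compete with coupling. The fallback is a base-free Stille union. It sets out from aldehyde 10, which is olefinated with tributyl(dibromomethyl)stannane, CrCl2 and LiI in THF/DMF to the all-E C31 decaenyl tributylstannane F1. F1 is then coupled with triflate 19 (Pd2(dba)3, AsPh3, LiCl, NMP, 40 °C, dark) and the route is rejoined at target 20.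

Step 7. Divalent chromium may transfer single electrons to the long polyenal (pinacol-type coupling, erosion of alkene geometry), or the boronate may be lost by protodeboronation during isolation. The fallback is a chromium-free boron-Wittig olefination. It sets out from aldehyde 10, which is treated at −78 °C in THF with the anion made from bis(4,4,5,5-tetramethyl-1,3,2-dioxaborolan-2-yl)methane and lithium 2,2,6,6-tetramethylpiperidide. Addition and elimination of a boron–oxygen fragment should give the E-alkenyl boronate directly, rejoining the route at boronate 13; no compound outside the list arises on this way (F0).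

Step 10. Enolisation of the hindered ketone may be sluggish, which gives triflic anhydride time to attack the ester carbonyl and lets liberated acid isomerise the Z alkene. The fallback moves the triflation ahead of the acylation so that a strong base can be used. It sets out from actinol 16, which is silylated (TBSCl, imidazole, DMF) to (4R,6R)-4-(tert-butyldimethylsilyloxy)-2,2,6-trimethylcyclohexanone F2. Deprotonation with KN(SiMe3)2 and trapping with N-phenylbis(trifluoromethanesulfonimide) in THF at −78 °C gives (R)-4-(tert-butyldimethylsilyloxy)-2,6,6-trimethylcyclohex-1-en-1-yl triflate F3. HF·pyridine in THF frees (R)-4-hydroxy-2,6,6-trimethylcyclohex-1-en-1-yl triflate F4, and acylation with oleoyl chloride 17 (pyridine, DMAP, CH2Cl2) rejoins the route at triflate 19.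

Further compounds
F1 | step 11 | all-E C31 decaenyl tributylstannane | CCCC[Sn](CCCC)(CCCC)/C=C/C(C)=C/C=C/C(C)=C/C=C/C=C(C)/C=C/C=C(C)/C=C/C1=C(C)CCCC1(C)C
F0 | step 7 | none | none
F2 | step 10 | (4R,6R)-4-(tert-butyldimethylsilyloxy)-2,2,6-trimethylcyclohexanone | CC(C)(C)[Si](C)(C)O[C@@H]1C[C@@H](C)C(=O)C(C)(C)C1
F3 | step 10 | (R)-4-(tert-butyldimethylsilyloxy)-2,6,6-trimethylcyclohex-1-en-1-yl triflate | CC(C)(C)[Si](C)(C)O[C@@H]1CC(C)=C(OS(=O)(=O)C(F)(F)F)C(C)(C)C1
F4 | step 10 | (R)-4-hydroxy-2,6,6-trimethylcyclohex-1-en-1-yl triflate | O[C@@H]1CC(C)=C(OS(=O)(=O)C(F)(F)F)C(C)(C)C1
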